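**Plan**
Retrosynthesis: the spiro acylal is opened at the bond between the bridgehead oxygen and the ketal carbon, giving a 2-acyloxy-1,4-quinone (step 18), and this goes back to a phenol ester of chromenediol 7 (fragment A, from phloroglucinol).
In the cage, the bond between the quaternary alkoxy/prenyl carbon and the oxygenated bridgehead is cut together with the ketone–bridgehead bond in one retro-[4+2].
Enabling feature: the carbocycle made of the two O-bearing bridgeheads, the ester-bearing C=CH and the CH2–CH unit is a disguised 1,4-dioxygenated 2-acylcyclohexa-1,3-diene, and the ketone carbon with its alkoxy/prenyl neighbour is a ketene equivalent hanging from the gem-dimethyl carbinol oxygen, two atoms from the diene terminus.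
Forward: fragment A (steps 1–4); chiral 4-silyloxycyclohexenone, aldol with acetone, O–H insertion, prenylation, thioester (5–12); iodination and carbonylative union with 7 (13–14); silylation/cycloaddition closes the oxolane and the bicyclo[2.2.2]octenone at once (15); desilylation, quinone, spiro acylal (16–18).
Stereochemistry: asymmetric transfer hydrogenation sets a sacrificial silyloxy centre that directs the aldol; the aldol centre alone dictates the three cage centres in step 15; the spiro carbon and its CH neighbour settle under thermodynamic control in step 18.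

Key step: step 15

Assumption: the target's configuration at the spiro acylal carbon and at the adjacent prenyl-bearing CH is taken to be the thermodynamically preferred one, since both centres can equilibrate (retro-oxa-Michael addition, enolisation).

Step 1
Reactants: 1 phloroglucinol (benzene-1,3,5-triol); 2 3-methylbut-2-enal
Product: 3 2,2-dimethyl-2H-chromene-5,7-diol
Conditions: pyridine, 110 °C, 1 in excess
Reagents that add atoms: none
Why: Knoevenagel-type C-alkylation of the triol by the enal, dehydration to an ortho-quinone methide and oxa-6π electrocyclisation (the standard chromene annulation of resorcinols) should give the chromene, and the excess of 1 limits double annulation.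

Step 2
Reactants: 3
Product: 4 5,7-bis(methoxymethoxy)-2,2-dimethyl-2H-chromene
Conditions: MOMCl, i-Pr2NEt, CH2Cl2, 0 °C to rt
Reagents that add atoms: chloromethyl methyl ether, COCCl
Why: Williamson-type acetal ether formation protects both phenols and installs the directing groups for the next step.

Step 3
Reactants: 4; 5 1-bromo-3-methylbut-2-ene (prenyl bromide)
Product: 6 5,7-bis(methoxymethoxy)-2,2-dimethyl-6-(3-methylbut-2-en-1-yl)-2H-chromene
Conditions: n-BuLi, THF, 0 °C; CuI (10 mol%), then 5, −78 °C to rt
Reagents that add atoms: none
Why: Directed ortho-metalation should take place at the ring CH flanked by both methoxymethoxy groups (position 6) in preference to position 8, which has only one such neighbour, and copper-mediated SN2 alkylation then attaches the prenyl group without allylic transposition.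

Step 4
Reactants: 6
Product: 7 2,2-dimethyl-6-(3-methylbut-2-en-1-yl)-2H-chromene-5,7-diol (fragment A)
Conditions: 3 M HCl, MeOH, 40 °C
Reagents that add atoms: none
Why: Acid-catalysed acetal methanolysis frees both phenols under conditions mild enough to leave the prenyl and chromene double bonds untouched.

Step 5
Reactants: 8 1,4-dioxaspiro[4.5]dec-6-en-8-one
Product: 9 (R)-1,4-dioxaspiro[4.5]dec-6-en-8-ol
Conditions: RuCl[(R,R)-TsDPEN](p-cymene) (1 mol%), HCO2H/Et3N (5:2), CH2Cl2, rt
Reagents that add atoms: none
Why: Noyori-type asymmetric transfer hydrogenation reduces the enone carbonyl 1,2, with the alkene acting as the large group, so the chiral ruthenium hydride should set the R carbinol centre, which serves only to relay chirality.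

Step 6
Reactants: 9
Product: 10 (R)-8-[(tert-butyldimethylsilyl)oxy]-1,4-dioxaspiro[4.5]dec-6-ene
Conditions: TBSCl, imidazole, DMF, rt
Reagents that add atoms: tert-butyldimethylsilyl chloride, CC(C)(C)[Si](C)(C)Cl
Why: Standard silylation of the secondary allylic alcohol; this silyl ether later becomes the silyloxy group of the diene and the bridgehead oxygen.

Step 7
Reactants: 10
Product: 11 (R)-4-[(tert-butyldimethylsilyl)oxy]cyclohex-2-en-1-one
Conditions: PPTS, acetone/H2O, 50 °C
Reagents that add atoms: water, O
Why: Acid-catalysed hydrolysis of the dioxolane unmasks the ketone, now conjugated with the ring alkene, without touching the allylic silyl ether or its stereocentre.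

Step 8
Reactants: 11; 12 acetone
Product: 13 (4R,6S)-4-[(tert-butyldimethylsilyl)oxy]-6-(2-hydroxypropan-2-yl)cyclohex-2-en-1-one
Conditions: LiN(i-Pr)2 (LDA), THF, −78 °C; 12; AcOH quench at −78 °C
Reagents that add atoms: none
Why: Kinetic deprotonation at the alpha-prime CH2 gives the cross-conjugated lithium enolate, whose aldol addition to acetone should occur anti to the pseudoaxial silyloxy group (1,3-induction) and so set the S centre at C6, the only stereocentre carried into the cage.

Step 9
Reactants: 13; 14 dimethyl 2-diazomalonate
Product: 15 dimethyl 2-({2-[(1S,5R)-5-[(tert-butyldimethylsilyl)oxy]-2-oxocyclohex-3-en-1-yl]propan-2-yl}oxy)malonate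
Conditions: Rh2(OAc)4 (2 mol%), benzene, 80 °C, slow addition of 14
Reagents that add atoms: none
Why: Rhodium-carbenoid O–H insertion (through an oxonium ylide) etherifies the hindered tertiary alcohol under neutral conditions that avoid retro-aldol cleavage, and no stereocentre is formed.

Step 10
Reactants: 15; 5
Product: 16 dimethyl 2-({2-[(1S,5R)-5-[(tert-butyldimethylsilyl)oxy]-2-oxocyclohex-3-en-1-yl]propan-2-yl}oxy)-2-(3-methylbut-2-en-1-yl)malonate
Conditions: Cs2CO3, DMF, 0 °C to rt
Reagents that add atoms: none
Why: The alkoxymalonate C–H is acidic enough for carbonate-mediated SN2 alkylation, so the prenyl group is introduced without a base strong enough to enolise the ring ketone and epimerise the adjacent stereocentre.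

Step 11
Reactants: 16
Product: 18 2-({2-[(1S,5R)-5-[(tert-butyldimethylsilyl)oxy]-2-oxocyclohex-3-en-1-yl]propan-2-yl}oxy)-5-methylhex-4-enoic acid (both epimers at C2 of the acid), via alkoxymalonic diacid 17 (not isolated)
Conditions: Me3SnOH, 1,2-dichloroethane, 80 °C; 1 M HCl work-up; toluene, 100 °C
Reagents that add atoms: trimethyltin hydroxide, C[Sn](C)(C)O
Why: Trimethyltin hydroxide cleaves both methyl esters under near-neutral conditions and the alkoxymalonic acid then loses CO2 on heating (malonic acid decarboxylation); the new centre forms unselectively and is planarised again in step 15.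

Step 12
Reactants: 18; 19 ethanethiol
Product: 20 S-ethyl 2-({2-[(1S,5R)-5-[(tert-butyldimethylsilyl)oxy]-2-oxocyclohex-3-en-1-yl]propan-2-yl}oxy)-5-methylhex-4-enethioate (epimers at C2)
Conditions: EDC·HCl, DMAP (10 mol%), CH2Cl2, −20 to 0 °C
Reagents that add atoms: none
Why: Steglich-type carbodiimide thioesterification at low temperature (to keep thiol conjugate addition to the enone slow) gives the thioester, chosen because it is enolised under soft conditions and carries the acyl carbon at the ketone oxidation level.

Step 13
Reactants: 20
Product: 21 S-ethyl 2-({2-[(1S,5R)-5-[(tert-butyldimethylsilyl)oxy]-3-iodo-2-oxocyclohex-3-en-1-yl]propan-2-yl}oxy)-5-methylhex-4-enethioate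
Conditions: I2, pyridine, CH2Cl2, 0 °C to rt
Reagents that add atoms: iodine, II
Why: Amine-mediated alpha-iodination of the enone (conjugate addition of pyridine, iodination of the enolate, elimination) gives the vinyl iodide needed for carbonylation.

Step 14
Reactants: 21; 7
Product: 22 5-hydroxy-2,2-dimethyl-6-(3-methylbut-2-en-1-yl)-2H-chromen-7-yl (3R,5S)-3-[(tert-butyldimethylsilyl)oxy]-5-[2-({1-(ethylsulfanyl)-5-methyl-1-oxohex-4-en-2-yl}oxy)propan-2-yl]-6-oxocyclohex-1-ene-1-carboxylate (may sit partly as its chelated dienol tautomer)
Conditions: Pd(OAc)2 (5 mol%), Xantphos (6 mol%), CO (1 atm), Et3N, toluene, 45 °C, 7 in excess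
Reagents that add atoms: carbon monoxide, [C-]#[O+]
Why: Palladium-catalysed carbonylative esterification (oxidative addition of the vinyl iodide to zerovalent palladium, CO insertion, acyl transfer to phenoxide) should acylate the hydroxyl at position 7 of the chromene, which has only one ortho substituent, and brings in the carboxyl carbon and fragment A together.

Step 15
Reactants: 22
Product: 25 caged cycloadduct: bicyclo[2.2.2]octene bridged by the gem-dimethyl oxolane; both bridgehead oxygens silylated (trimethylsilyl next to the quaternary carbon and tert-butyldimethylsilyl at the other bridgehead); ketone carbon masked as O-trimethylsilyl S-ethyl monothioketal (both epimers); aryl ester with the phenol as trimethylsilyl ether; cage configuration as in the target, via silyl dienol ether 23 (not isolated), via ketene silyl thioacetal 24 (not isolated)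
Conditions: TMSOTf (3.5 equiv), Et3N, CH2Cl2, −20 °C to rt; solvent exchange to toluene, 100 °C, argon
Reagents that add atoms: trimethylsilyl trifluoromethanesulfonate, C[Si](C)(C)OS(=O)(=O)C(F)(F)F
Why: Soft enolisation silylates the vinylogous beta-keto ester at oxygen with loss of the gamma proton, and also the phenol and the thioester, giving a 2-(aryloxycarbonyl)-1,4-bis(silyloxy)cyclohexa-1,3-diene with a ketene O-silyl S-ethyl acetal tethered through the gem-dimethyl carbinol oxygen; on heating these should combine in an intramolecular Diels–Alder reaction of inverse electron demand, which in the asynchronous limit is a Mukaiyama–Michael addition to the diene terminus followed by vinylogous Claisen-type closure. The closest known reaction type is the intramolecular Diels–Alder reaction of 6-alkoxycyclohexa-2,4-dienones (masked ortho-benzoquinones) with an alkene tethered through the ketal oxygen, here with the roles of the two saturated bridges exchanged. The oxolane is closed by the bond between the alkoxy/prenyl-bearing ketene-acetal carbon and the adjacent silyloxy diene terminus (five-membered, exo-type closure imposed by the two-atom CMe2–O tether), and the bicyclo[2.2.2]octene by the bond between the acetal carbon and the far diene terminus, both suprafacial. The two bridgeheads and the quaternary alkoxy carbon are fixed by the single ring stereocentre: the tether reaches only the diene face syn to the 2-alkoxypropan-2-yl group, and the quaternary carbon has no choice because its oxygen is in the tether and its acetal carbon must span the ring (prenyl endo); the thioketal carbon forms as a mixture that converges in step 16. The step needs chemoselective enolisation (thioester and gamma proton, not the ring CH next to the diene) and periselectivity for the carbocyclic diene over a hetero-Diels–Alder through the enoate carbonyl; the first should follow from the acidity order when silylation is finished at or below room temperature before heating, the second from the short tether, which holds the ketene acetal over the ring and away from the exocyclic ester.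

Step 16
Reactants: 25
Product: 26 caged keto diol aryl ester: both bridgehead hydroxyls free, cage ketone free, phenol at position 5 of the chromene free
Conditions: HF·pyridine, THF/pyridine, 0 °C to rt
Reagents that add atoms: none
Why: Fluoride cleaves all four silyl ethers under acidic conditions, the desilylated monothioketal collapses to the ketone with loss of ethanethiol, and the non-basic medium spares the aryl ester and the beta-hydroxy ketone (no retro-aldol).

Step 17
Reactants: 26
Product: 27 2-acyloxyquinone: 2,2-dimethyl-6-(3-methylbut-2-en-1-yl)-5,8-dioxo-5,8-dihydro-2H-chromen-7-yl ester of the caged hydroxy acid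
Conditions: (KSO3)2NO, KH2PO4, acetone/H2O, 0 °C
Reagents that add atoms: potassium nitrosodisulfonate (Fremy's salt), [K+].[K+].[O-]S(=O)(=O)N([O])S(=O)(=O)[O-]
Why: Teuber oxidation converts the free phenol, whose para position is unsubstituted, into the para-quinone and leaves alkenes, esters and tertiary alcohols alone; the ester thereby becomes a vinylogous mixed anhydride.

Step 18
Reactants: 27
Product: 28 target CNP0222516.1
Conditions: (PhO)2P(O)OH (10 mol%), CH2Cl2, 4 Å molecular sieves, rt
Reagents that add atoms: none
Why: Proposed new method: the ester holds the bridgehead tertiary hydroxyl in reach of the acyloxy-bearing quinone carbon (the beta carbon of the enedione), so acid-catalysed 6-exo-trig oxa-Michael addition and C-protonation of the resulting enol should give the spiro 1,3-dioxan-4-one, which is the tetrahedral intermediate of a vinylogous transesterification, retained because the carboxylate is held in the six-membered ring; the closest known reaction types are acid-catalysed additions of alcohols to enol ethers and to 2-alkoxy- or 2-acyloxyquinones (spiroketalisation, vinylogous ester exchange) and the mixed acyloxy–alkoxy ketals of ortho-quinones from Wessely oxidation; both new centres are reversible and should settle to the thermodynamic configuration.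

**Compound list**
1 | phloroglucinol | Oc1cc(O)cc(O)c1 | starting material
2 | 3-methylbut-2-enal | CC(C)=CC=O | starting material
3 | 2,2-dimethyl-2H-chromene-5,7-diol | CC1(C)C=Cc2c(O)cc(O)cc2O1 | intermediate
4 | 5,7-bis(methoxymethoxy)-2,2-dimethyl-2H-chromene | CC1(C)C=Cc2c(OCOC)cc(OCOC)cc2O1 | intermediate
5 | 1-bromo-3-methylbut-2-ene | CC(C)=CCBr | starting material
6 | 5,7-bis(methoxymethoxy)-2,2-dimethyl-6-(3-methylbut-2-en-1-yl)-2H-chromene | CC(C)=CCc1c(OCOC)cc2OC(C)(C)C=Cc2c1OCOC | intermediate
7 | 2,2-dimethyl-6-(3-methylbut-2-en-1-yl)-2H-chromene-5,7-diol (fragment A) | CC(C)=CCc1c(O)cc2OC(C)(C)C=Cc2c1O | intermediate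
8 | 1,4-dioxaspiro[4.5]dec-6-en-8-one | O=C1C=CC2(CC1)OCCO2 | starting material
9 | (R)-1,4-dioxaspiro[4.5]dec-6-en-8-ol | O[C@H]1C=CC2(OCCO2)CC1 | intermediate
10 | (R)-8-[(tert-butyldimethylsilyl)oxy]-1,4-dioxaspiro[4.5]dec-6-ene | CC(C)(C)[Si](C)(C)O[C@H]1C=CC2(OCCO2)CC1 | intermediate
11 | (R)-4-[(tert-butyldimethylsilyl)oxy]cyclohex-2-en-1-one | CC(C)(C)[Si](C)(C)O[C@H]1C=CC(=O)CC1 | intermediate
12 | acetone | CC(C)=O | starting material
13 | (4R,6S)-4-[(tert-butyldimethylsilyl)oxy]-6-(2-hydroxypropan-2-yl)cyclohex-2-en-1-one | O=C1C=C[C@H](O[Si](C)(C)C(C)(C)C)C[C@H]1C(C)(C)O | intermediate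
14 | dimethyl 2-diazomalonate | COC(=O)C(=[N+]=[N-])C(=O)OC | starting material
15 | dimethyl alkoxymalonate of 13 | O=C1C=C[C@H](O[Si](C)(C)C(C)(C)C)C[C@H]1C(C)(C)OC(C(=O)OC)C(=O)OC | intermediate
16 | dimethyl alkoxy(prenyl)malonate | O=C1C=C[C@H](O[Si](C)(C)C(C)(C)C)C[C@H]1C(C)(C)OC(CC=C(C)C)(C(=O)OC)C(=O)OC | intermediate
17 | alkoxy(prenyl)malonic diacid | O=C1C=C[C@H](O[Si](C)(C)C(C)(C)C)C[C@H]1C(C)(C)OC(CC=C(C)C)(C(=O)O)C(=O)O | intermediate (not isolated)
18 | 2-alkoxy-5-methylhex-4-enoic acid (epimers at C2) | O=C1C=C[C@H](O[Si](C)(C)C(C)(C)C)C[C@H]1C(C)(C)OC(CC=C(C)C)C(=O)O | intermediate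
19 | ethanethiol | CCS | starting material
20 | S-ethyl thioester of 18 | O=C1C=C[C@H](O[Si](C)(C)C(C)(C)C)C[C@H]1C(C)(C)OC(CC=C(C)C)C(=O)SCC | intermediate
21 | 2-iodoenone thioester | O=C1C(I)=C[C@H](O[Si](C)(C)C(C)(C)C)C[C@H]1C(C)(C)OC(CC=C(C)C)C(=O)SCC | intermediate
22 | aryl 6-oxocyclohex-1-ene-1-carboxylate (ester with the 7-hydroxyl of 7) | O=C1C(C(=O)Oc2cc3OC(C)(C)C=Cc3c(O)c2CC=C(C)C)=C[C@H](O[Si](C)(C)C(C)(C)C)C[C@H]1C(C)(C)OC(CC=C(C)C)C(=O)SCC | intermediate
23 | silyl dienol ether (1-trimethylsilyloxy-4-tert-butyldimethylsilyloxy-cyclohexa-1,3-diene, aryl ester at C2, phenol silylated) | C[Si](C)(C)OC1=C(C(=O)Oc2cc3OC(C)(C)C=Cc3c(O[Si](C)(C)C)c2CC=C(C)C)C=C(O[Si](C)(C)C(C)(C)C)C[C@H]1C(C)(C)OC(CC=C(C)C)C(=O)SCC | intermediate (not isolated)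
24 | ketene O-trimethylsilyl S-ethyl acetal of 23 (either alkene geometry) | C[Si](C)(C)OC1=C(C(=O)Oc2cc3OC(C)(C)C=Cc3c(O[Si](C)(C)C)c2CC=C(C)C)C=C(O[Si](C)(C)C(C)(C)C)C[C@H]1C(C)(C)OC(CC=C(C)C)=C(O[Si](C)(C)C)SCC | intermediate (not isolated)
25 | caged cycloadduct, O-silyl S-ethyl monothioketal (epimers at the thioketal carbon) | CC(C)=CCc1c(OC(=O)C2=C[C@]3(O[Si](C)(C)C(C)(C)C)C[C@H]4C(C)(C)O[C@@](CC=C(C)C)(C3(O[Si](C)(C)C)SCC)[C@@]24O[Si](C)(C)C)cc2OC(C)(C)C=Cc2c1O[Si](C)(C)C | intermediate
26 | caged keto diol aryl ester, free phenol | CC(C)=CCc1c(OC(=O)C2=C[C@]3(O)C[C@H]4C(C)(C)O[C@@](CC=C(C)C)(C3=O)[C@@]24O)cc2OC(C)(C)C=Cc2c1O | intermediate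
27 | 2-acyloxy-1,4-quinone | CC(C)=CCC1=C(OC(=O)C2=C[C@]3(O)C[C@H]4C(C)(C)O[C@@](CC=C(C)C)(C3=O)[C@@]24O)C(=O)C2=C(C=CC(C)(C)O2)C1=O | intermediate
28 | CNP0222516.1 | CC(C)=CC[C@H]1C(=O)C2=C(OC(C)(C)C=C2)C(=O)[C@@]12OC(=O)C1=C[C@]3(O)C[C@H]4C(C)(C)O[C@@](CC=C(C)C)(C3=O)[C@@]14O2 | target

**Step count and risks**
Total steps: 18. Longest linear sequence: 14 steps (8 to 28, steps 5–18); fragment A (steps 1–4) enters at step 14.

1. Step 18 (Proposed new method). What may go wrong: the ring–chain equilibrium may not favour the acylal, or the vinylogous anhydride may lose or transfer its acyl group faster than the hindered bridgehead hydroxyl adds; the free beta-hydroxy ketone may also undergo retro-aldol opening. Fallback with known reaction types, from 27 back to 28: 27 is first rearranged by base-mediated addition–elimination (Cs2CO3, MeCN, 0 °C), a vinylogous transesterification in which the bridgehead alkoxide displaces the carboxylate at the quinone carbon, to the 2-alkoxyquinone carboxylic acid F1. The carboxylic acid is then added across the enol ether double bond of F1 under acid catalysis (camphorsulfonic acid, CH2Cl2), the standard hydroacyloxylation route to acylals, which closes the lactone from the other oxygen and gives 28.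

2. Step 15 (key step). What may go wrong: steric congestion (four contiguous fully substituted carbons are created) may stop the cycloaddition, the diene may aromatise by oxidation, or soft enolisation may also remove the ring CH next to the diene and erode the stereocentre. Fallback, from 20 back to 26: the dienophile carbon is lowered to the aldehyde level, so that a trisubstituted enol silyl ether, formed under the mildest conditions, replaces the ketene thioacetal. Fukuyama reduction of 20 (Et3SiH, Pd/C, acetone, rt) should give the aldehyde F2. Iodination as in step 13 gives the iodoenone F3, and carbonylative esterification with 7 as in step 14 gives the aryl ester F4. TMSOTf/Et3N and heating as in step 15 should give the cycloadduct F5, in which the former aldehyde carbon is a silyl-protected secondary carbinol. HF·pyridine gives the alcohol F6, and Parikh–Doering oxidation (SO3·pyridine, DMSO, i-Pr2NEt) of its only secondary hydroxyl returns to 26.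

3. Step 14. What may go wrong: poor site selectivity between the two phenolic hydroxyls of 7, slow acyl transfer to a hindered phenoxide, or loss of the sensitive alkylidene beta-keto ester under the basic carbonylation conditions. Fallback, from 21 back to 22: methoxycarbonylation of 21 (Pd(OAc)2, PPh3, CO, MeOH, Et3N) gives the methyl ester F7. Heating F7 with 7 in toluene (110 °C, methanol distilled off) exchanges the ester through the acylketene formed from its dienol tautomer (thermal beta-keto ester transesterification), where the less hindered phenol traps the ketene, and gives 22.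

**Further compounds**
F1 | step 18 | 2-alkoxyquinone carboxylic acid (bridgehead oxygen of the caged acid bonded to C7 of 2,2-dimethyl-6-prenyl-2H-chromene-5,8-dione) | OC(=O)C1=C[C@]3(O)C[C@H]4C(C)(C)O[C@@](CC=C(C)C)(C3=O)[C@@]14OC5=C(CC=C(C)C)C(=O)C6=C(OC(C)(C)C=C6)C5=O
F2 | step 15 | 2-({2-[(1S,5R)-5-[(tert-butyldimethylsilyl)oxy]-2-oxocyclohex-3-en-1-yl]propan-2-yl}oxy)-5-methylhex-4-enal | O=C1C=C[C@H](O[Si](C)(C)C(C)(C)C)C[C@H]1C(C)(C)OC(CC=C(C)C)C=O
F3 | step 15 | 2-iodoenone aldehyde | O=C1C(I)=C[C@H](O[Si](C)(C)C(C)(C)C)C[C@H]1C(C)(C)OC(CC=C(C)C)C=O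
F4 | step 15 | aryl ester aldehyde (aldehyde analogue of 22) | O=C1C(C(=O)Oc2cc3OC(C)(C)C=Cc3c(O)c2CC=C(C)C)=C[C@H](O[Si](C)(C)C(C)(C)C)C[C@H]1C(C)(C)OC(CC=C(C)C)C=O
F5 | step 15 | caged cycloadduct with silyl-protected secondary carbinol (epimers at the carbinol carbon) | CC(C)=CCc1c(OC(=O)C2=C[C@]3(O[Si](C)(C)C(C)(C)C)C[C@H]4C(C)(C)O[C@@](CC=C(C)C)(C3O[Si](C)(C)C)[C@@]24O[Si](C)(C)C)cc2OC(C)(C)C=Cc2c1O[Si](C)(C)C
F6 | step 15 | caged triol aryl ester with free phenol (secondary alcohol in place of the ketone of 26) | CC(C)=CCc1c(OC(=O)C2=C[C@]3(O)C[C@H]4C(C)(C)O[C@@](CC=C(C)C)(C3O)[C@@]24O)cc2OC(C)(C)C=Cc2c1O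
F7 | step 14 | methyl (3R,5S)-3-[(tert-butyldimethylsilyl)oxy]-5-[2-({1-(ethylsulfanyl)-5-methyl-1-oxohex-4-en-2-yl}oxy)propan-2-yl]-6-oxocyclohex-1-ene-1-carboxylate | O=C1C(C(=O)OC)=C[C@H](O[Si](C)(C)C(C)(C)C)C[C@H]1C(C)(C)OC(CC=C(C)C)C(=O)SCC
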